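(All runs stem from a simulated flask with constants of no real substance; scatter was added.)

Noon was charged with twice the Z of midnight, yet at 4.00 h noon has 39.0% of it left and midnight 39.5%. Your flask, at 15 mM, lies between the two charges, so you can bracket it.

in all of them: X 1.5 mM (held)

| charge | Z | Q | remark | time |
|---|---|---|---|---|
| midnight | 10 mM | 0.30 mM | run made earlier |  |
| noon | 22 mM | 0.30 mM | run made earlier |  |
| dawn | 15 mM | 0.15 mM | run made earlier |  |
| flask | 15 mM | 0.30 mM |  | 6.0 h |

| run | time / h | E / % | Z / % |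
|---|---|---|---|
| midnight | 0.250 | 6.3 | 94.6 |
| midnight | 0.667 | 17.1 | 87.1 |
| midnight | 1.33 | 26.0 | 71.8 |
| midnight | 2.00 | 35.4 | 61.2 |
| midnight | 3.00 | 50.5 | 48.9 |
| midnight | 4.00 | 59.6 | 39.5 |
| noon | 0.667 | 14.5 | 85.5 |
| noon | 1.33 | 26.4 | 71.8 |
| noon | 2.00 | 37.6 | 63.6 |
| noon | 2.50 | 44.5 | 55.4 |
| noon | 3.00 | 50.1 | 50.6 |
| noon | 4.00 | 60.0 | 39.0 |
| dawn | 0.250 | 5.3 | 95.4 |
| dawn | 0.500 | 7.5 | 93.3 |
| dawn | 1.00 | 13.4 | 86.3 |
| dawn | 2.00 | 26.1 | 76.0 |
| dawn | 4.00 | 42.4 | 57.2 |

(each reading ± 1 percentage point)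

1. E at 6.0 h, in percent of the Z charged
2. concentration of L in solution at 1.5 h, in percent of saturation
3. the change that raises the amount of E at 6.0 h, in percent of the Z charged most ("none" if none brings more than 2 percentage points) (ash / cedar / elm / none)
4. amount of E at 6.0 h, in percent of the Z charged, after elm

- ash: doubling the transfer coefficient of X, all else as stated
- cedar: doubling the amount of Q, all else as stated
- elm: doubling the saturation concentration of X, all else as stated

- at the start none of X is in solution
- L is what X becomes in solution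

Noon's Z gives 0.235 h⁻¹. Midnight's E, read as Z gone, gives 0.227 h⁻¹. These are two readings of the pace, the natural log of charged over left, per hour: the pseudo-first-order constant. Carried to 6.0 h, they put E between 74.3% and 75.6%.

Midnight's first reading already gives 0.222 h⁻¹, with no visible lag. So I put L close to 1.5 mM by 1.5 h and expect little from ash.

Dawn, with half the Q, reads 0.140 h⁻¹. If doubling Q repeats that step, cedar gives about 90.6%. For elm the bracket is wide. It runs from 74.3% with the pace unchanged to 94.0% with the pace doubled.

The forecast says 75.5%, against your 74.3% to 75.6%. It puts L at 98% of saturation at 1.5 h, names elm as the best change, and gives 93% after elm. On elm it warns: “No run varied X, so its order is an assumption”.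

The flask gives 75.4%, inside the bracket, with L at 99.0% of saturation at 1.5 h.

    Z + L + Q → Q + E (k = 1.10 × 10⁶ L² mol⁻² h⁻¹)
    X ⇌ L, rate k2*(csat - [L]) (kL = 170 h⁻¹)
    2 Q ⇌ J (K = 3900 L mol⁻¹, k = 41000 L mol⁻¹ h⁻¹)

The best change is elm, worth 19 percentage points, against 13 points for cedar and 0.16 points for ash. The flask's own pace is 0.234 h⁻¹. Doubled, it gives 94.0% at 6.0 h, and the elm flask stands at 94.0%.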